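**Retrosynthetic overview**
1. Target 20 ⇐ silyl-protected phthalide 19 ⇐ hydroxy amide 18. Acid closes the C1–O2 bond of the five-membered lactone with loss of diisopropylamine; this is the only ring made, and it closes after the key step.
2. 18 ⇐ aryne 16 (C7a≡C3a) + α-lithiated carbamate 15. Carbanion addition forms C3a–C3, then the carbamoyl group migrates from O2 to C7a to form C7a–C1; C3 is set by the chiral diamine.
3. Feature used: C7a and C3a are adjacent carbons of the benzene ring and carry C1 and C3 of the lactone ring. The C7 methoxy group flanks C7a and polarises the aryne, and O2–C1(=O) is the O–C(=O) unit of an O-alkyl carbamate of the C3 alcohol.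
4. Carbamate 9 ⇐ Grignard reagent 7 of 10-bromodecyl carbamate 3 + Weinreb amide 6 from (S)-γ-valerolactone (C13' is bought), then dioxolane formation.
5. Aryne precursor 14 ⇐ 5-iodovanillin 10 by Dakin oxidation, selective silylation and triflation (triflate on C7a, iodide on C3a).

Key step: step 9

Remarks on the chemistry (assumptions):
- Numbering: phthalide C1 (C=O), O2, C3, C3a, C4–C7, C7a; side chain C1'–C14' counted from C3. The target is 3S,13'S.
- The lithiated carbamate is assumed to attack the aryne with retention at carbon (syn carbolithiation), as it does with most electrophiles. On that basis (+)-sparteine leads to 3S. If the addition goes with inversion, (−)-sparteine is used and nothing else changes.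
- The isomeric precursor with iodide on C7a and triflate on C3a would release the same aryne. It is not used because iodination of a 3-methoxy-5-silyloxyphenol has three activated positions and no reliable regiocontrol, whereas 5-iodovanillin fixes all four substituents.

**Route**

Step 1
Reactants: 1 10-bromodecan-1-ol; 2 N,N-diisopropylcarbamoyl chloride
Product: 3 10-bromodecyl N,N-diisopropylcarbamate
Conditions: NaH, THF, 0 °C → rt
Reagents that add atoms: none
Why: O-carbamoylation of the sodium alkoxide (acyl substitution at the carbamoyl chloride) should be much faster in THF than Williamson attack on the primary bromide, and the insoluble NaCl cannot exchange the bromide.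

Step 2
Reactants: 4 (S)-γ-valerolactone
Product: 5 (S)-4-hydroxy-N-methoxy-N-methylpentanamide
Conditions: MeNH(OMe)·HCl, i-PrMgCl, THF, −20 → 0 °C
Reagents that add atoms: N,O-dimethylhydroxylamine hydrochloride, CNOC.Cl
Why: Aminolysis of the lactone by the magnesium amide (Weinreb amide formation) opens the ring at the acyl carbon, so the C–O bond of the stereocentre that becomes C13' is untouched.

Step 3
Reactants: 5 (S)-4-hydroxy-N-methoxy-N-methylpentanamide
Product: 6 (S)-4-(tert-butyldimethylsilyloxy)-N-methoxy-N-methylpentanamide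
Conditions: TBSCl, imidazole, DMF, rt
Reagents that add atoms: tert-butyldimethylsilyl chloride, CC(C)(C)[Si](C)(C)Cl
Why: Silylation of the secondary alcohol stops relactonization and gives an ether that tolerates Grignard and organolithium reagents.

Step 4
Reactants: 3 10-bromodecyl N,N-diisopropylcarbamate; 6 (S)-4-(tert-butyldimethylsilyloxy)-N-methoxy-N-methylpentanamide
Product: 8 (14S)-14-(tert-butyldimethylsilyloxy)-11-oxopentadecyl N,N-diisopropylcarbamate, via Grignard reagent 7 (not isolated)
Conditions: Mg, I2 (cat.), THF, 40 °C; then 6, 0 °C → rt; aq. NH4Cl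
Reagents that add atoms: none
Why: Grignard addition to a Weinreb amide stops at the ketone through the magnesium-chelated tetrahedral intermediate, and the hindered N,N-diisopropylcarbamate should be inert to alkylmagnesium halides at these temperatures.

Step 5
Reactants: 8 (14S)-14-(tert-butyldimethylsilyloxy)-11-oxopentadecyl N,N-diisopropylcarbamate
Product: 9 10-{2-[(3S)-3-(tert-butyldimethylsilyloxy)butyl]-1,3-dioxolan-2-yl}decyl N,N-diisopropylcarbamate
Conditions: TMSOCH2CH2OTMS, TMSOTf (cat.), CH2Cl2, −78 °C; pyridine quench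
Reagents that add atoms: 1,2-bis(trimethylsilyloxy)ethane, C[Si](C)(C)OCCO[Si](C)(C)C
Why: Noyori ketalization at low temperature masks the C10' ketone against sec-butyllithium, and it is aprotic and mild enough to keep the secondary TBS ether and the carbamate.

Step 6
Reactants: 10 5-iodovanillin (4-hydroxy-3-iodo-5-methoxybenzaldehyde)
Product: 12 2-iodo-6-methoxybenzene-1,4-diol, via aryl formate 11 (not isolated)
Conditions: H2O2 (30% aq.), NaOH, THF–H2O, 0 °C, N2; then Na2S2O4, dilute HCl
Reagents that add atoms: hydrogen peroxide, OO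
Why: Dakin oxidation of a para-hydroxybenzaldehyde replaces the formyl group by hydroxyl through aryl migration to peroxide oxygen and hydrolysis of the formate, and the reductive work-up should return any quinone to the hydroquinone.

Step 7
Reactants: 12 2-iodo-6-methoxybenzene-1,4-diol
Product: 13 2-iodo-6-methoxy-4-(triisopropylsilyloxy)phenol
Conditions: TIPSCl (1.05 equiv), imidazole, DMF, 0 °C
Reagents that add atoms: triisopropylsilyl chloride, CC(C)[Si](Cl)(C(C)C)C(C)C
Why: Steric differentiation in silylation should put the bulky silyl group on the hydroxyl flanked by two hydrogens and not on the one flanked by iodine and methoxy.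

Step 8
Reactants: 13 2-iodo-6-methoxy-4-(triisopropylsilyloxy)phenol
Product: 14 2-iodo-6-methoxy-4-(triisopropylsilyloxy)phenyl trifluoromethanesulfonate
Conditions: Tf2O, pyridine, CH2Cl2, 0 °C
Reagents that add atoms: trifluoromethanesulfonic anhydride, O=S(=O)(OS(=O)(=O)C(F)(F)F)C(F)(F)F
Why: O-sulfonylation of the remaining phenol with the small, highly reactive anhydride should work despite the two ortho substituents and gives the ortho-iodoaryl triflate needed for low-temperature aryne release.

Step 9
Reactants: 9 10-{2-[(3S)-3-(tert-butyldimethylsilyloxy)butyl]-1,3-dioxolan-2-yl}decyl N,N-diisopropylcarbamate; 14 2-iodo-6-methoxy-4-(triisopropylsilyloxy)phenyl trifluoromethanesulfonate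
Product: 18 2-{(1S)-10-[2-((3S)-3-(tert-butyldimethylsilyloxy)butyl)-1,3-dioxolan-2-yl]-1-hydroxydecyl}-6-methoxy-N,N-diisopropyl-4-(triisopropylsilyloxy)benzamide, via lithiated carbamate 15 (not isolated), via aryne 16 (not isolated), via aryllithium 17 (not isolated)
Conditions: s-BuLi (1.1 equiv), (+)-sparteine (1.2 equiv), Et2O, −78 °C, 5 h; then 14 (1.1 equiv) in Et2O and n-BuLi (1.1 equiv) added simultaneously over 1 h, −78 °C; then → rt; aq. NH4Cl
Reagents that add atoms: none
Why: Proposed new method: sec-butyllithium with (+)-sparteine should remove the pro-R proton next to the carbamate oxygen of 9 to give the configurationally stable carbanion 15, while iodine–lithium exchange on 14 by n-BuLi and loss of lithium triflate at −78 °C release aryne 16; 15 adds to C3a (bond C3a–C3), and the resulting C7a aryllithium 17 attacks the carbamate carbonyl through a five-membered tetrahedral intermediate that collapses to the lithium alkoxide of 18 (bond C7a–C1). The closest known reaction types are the sparteine-mediated lithiation–substitution of O-alkyl carbamates, the addition of organolithiums to 3-methoxyarynes, and the anionic homo-Fries 1,4-carbamoyl shift of ortho-lithiated benzyl carbamates. No ring is closed in this step. The new stereocentre C3 is controlled by the sparteine enantiomer through the configuration of 15, assuming retentive attack on the aryne. Attack must occur at C3a and not at C7a, which the C7 methoxy group should secure by distorting the aryne towards attack at the distal carbon and by stabilising the C7a anion inductively. Carbanion 15 must also outcompete n-BuLi for the aryne, which the slow simultaneous addition should secure because n-BuLi is consumed by the faster iodine–lithium exchange.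

Step 10
Reactants: 18 the hydroxy amide from step 9
Product: 19 (3S)-3-[(13S)-13-hydroxy-10-oxotetradecyl]-7-methoxy-5-(triisopropylsilyloxy)isobenzofuran-1(3H)-one
Conditions: 3 M HCl, 1,4-dioxane, 70 °C
Reagents that add atoms: water, O
Why: Acid-catalysed lactonization of an ortho-(1-hydroxyalkyl) tertiary benzamide (hydroxyl attack on the protonated amide, loss of diisopropylamine) leaves the C3–O bond intact, so 3S is kept, while the same medium hydrolyses the dioxolane and the alkyl TBS ether and should spare the more acid-stable aryl triisopropylsilyl ether.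

Step 11
Reactants: 19 (3S)-3-[(13S)-13-hydroxy-10-oxotetradecyl]-7-methoxy-5-(triisopropylsilyloxy)isobenzofuran-1(3H)-one
Product: 20 (3S)-5-hydroxy-3-[(13S)-13-hydroxy-10-oxotetradecyl]-7-methoxyisobenzofuran-1(3H)-one
Conditions: Bu4NF, AcOH, THF, 0 °C
Reagents that add atoms: none
Why: Fluoride cleavage of the aryl silyl ether is fast, and the acetic acid buffer should keep the lactone, the C3 stereocentre and the 4-hydroxy ketone away from basic conditions.

**Compound list**
1 | 10-bromodecan-1-ol | OCCCCCCCCCCBr | starting material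
2 | N,N-diisopropylcarbamoyl chloride | CC(C)N(C(C)C)C(Cl)=O | starting material
3 | 10-bromodecyl N,N-diisopropylcarbamate | CC(C)N(C(C)C)C(=O)OCCCCCCCCCCBr | intermediate
4 | (S)-γ-valerolactone | C[C@H]1CCC(=O)O1 | starting material
5 | (S)-4-hydroxy-N-methoxy-N-methylpentanamide | C[C@H](O)CCC(=O)N(C)OC | intermediate
6 | (S)-4-(tert-butyldimethylsilyloxy)-N-methoxy-N-methylpentanamide | C[C@H](O[Si](C)(C)C(C)(C)C)CCC(=O)N(C)OC | intermediate
7 | 10-(N,N-diisopropylcarbamoyloxy)decylmagnesium bromide, not isolated | CC(C)N(C(C)C)C(=O)OCCCCCCCCCC[Mg]Br | intermediate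
8 | (14S)-14-(tert-butyldimethylsilyloxy)-11-oxopentadecyl N,N-diisopropylcarbamate | CC(C)N(C(C)C)C(=O)OCCCCCCCCCCC(=O)CC[C@H](C)O[Si](C)(C)C(C)(C)C | intermediate
9 | 10-{2-[(3S)-3-(tert-butyldimethylsilyloxy)butyl]-1,3-dioxolan-2-yl}decyl N,N-diisopropylcarbamate | CC(C)N(C(C)C)C(=O)OCCCCCCCCCCC1(CC[C@H](C)O[Si](C)(C)C(C)(C)C)OCCO1 | intermediate
10 | 5-iodovanillin (4-hydroxy-3-iodo-5-methoxybenzaldehyde) | COc1cc(C=O)cc(I)c1O | starting material
11 | 4-hydroxy-3-iodo-5-methoxyphenyl formate, not isolated | COc1cc(OC=O)cc(I)c1O | intermediate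
12 | 2-iodo-6-methoxybenzene-1,4-diol | COc1cc(O)cc(I)c1O | intermediate
13 | 2-iodo-6-methoxy-4-(triisopropylsilyloxy)phenol | COc1cc(O[Si](C(C)C)(C(C)C)C(C)C)cc(I)c1O | intermediate
14 | 2-iodo-6-methoxy-4-(triisopropylsilyloxy)phenyl trifluoromethanesulfonate | COc1cc(O[Si](C(C)C)(C(C)C)C(C)C)cc(I)c1OS(=O)(=O)C(F)(F)F | intermediate
15 | (1R)-1-lithio derivative of 9 as its (+)-sparteine complex, not isolated | CC(C)N(C(C)C)C(=O)O[C@H]([Li])CCCCCCCCCC1(CC[C@H](C)O[Si](C)(C)C(C)(C)C)OCCO1 | intermediate
16 | 3-methoxy-5-(triisopropylsilyloxy)benzyne (C7a≡C3a), not isolated | COC1=CC(O[Si](C(C)C)(C(C)C)C(C)C)=CC#C1 | intermediate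
17 | (1S)-1-[2-lithio-3-methoxy-5-(triisopropylsilyloxy)phenyl]-10-{2-[(3S)-3-(tert-butyldimethylsilyloxy)butyl]-1,3-dioxolan-2-yl}decyl N,N-diisopropylcarbamate, not isolated | COc1cc(O[Si](C(C)C)(C(C)C)C(C)C)cc([C@@H](OC(=O)N(C(C)C)C(C)C)CCCCCCCCCC2(CC[C@H](C)O[Si](C)(C)C(C)(C)C)OCCO2)c1[Li] | intermediate
18 | 2-{(1S)-10-[2-((3S)-3-(tert-butyldimethylsilyloxy)butyl)-1,3-dioxolan-2-yl]-1-hydroxydecyl}-6-methoxy-N,N-diisopropyl-4-(triisopropylsilyloxy)benzamide | COc1cc(O[Si](C(C)C)(C(C)C)C(C)C)cc([C@@H](O)CCCCCCCCCC2(CC[C@H](C)O[Si](C)(C)C(C)(C)C)OCCO2)c1C(=O)N(C(C)C)C(C)C | intermediate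
19 | (3S)-3-[(13S)-13-hydroxy-10-oxotetradecyl]-7-methoxy-5-(triisopropylsilyloxy)isobenzofuran-1(3H)-one | COc1cc(O[Si](C(C)C)(C(C)C)C(C)C)cc2c1C(=O)O[C@H]2CCCCCCCCCC(=O)CC[C@H](C)O | intermediate
20 | (3S)-5-hydroxy-3-[(13S)-13-hydroxy-10-oxotetradecyl]-7-methoxyisobenzofuran-1(3H)-one | COc1cc(O)cc2c1C(=O)O[C@H]2CCCCCCCCCC(=O)CC[C@H](C)O | target

**Totals**
Total step count: 11. Longest linear sequence: 7 steps (steps 2, 3, 4, 5, 9, 10, 11).

**Steps most likely to fail**

1. Step 9 (proposed new method). Carbanion 15 may be consumed by iodine–lithium exchange with 14, or the aryne may be captured by n-BuLi or by aryllithium 17 before the carbamoyl shift. The addition may also lose stereochemical fidelity. The fallback makes the same two bonds one at a time by known reactions; it sets out from 9 and returns at 19.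
 - Commercial 3-bromo-5-methoxyphenol would be silylated (TIPSCl, imidazole, DMF) to (3-bromo-5-methoxyphenoxy)triisopropylsilane F1. Miyaura borylation (B2pin2, Pd(dppf)Cl2, KOAc, dioxane, 80 °C) would then give 2-[3-methoxy-5-(triisopropylsilyloxy)phenyl]-4,4,5,5-tetramethyl-1,3,2-dioxaborolane F2.
 - Carbanion 15, made from 9 as in step 9, would be added to F2 at −78 °C. The boronate complex should undergo the 1,2-aryl shift with loss of the carbamate on warming with MgBr2·OEt2, and NaBO3·4H2O oxidation would give (1S)-1-[3-methoxy-5-(triisopropylsilyloxy)phenyl]-10-{2-[(3S)-3-(tert-butyldimethylsilyloxy)butyl]-1,3-dioxolan-2-yl}decan-1-ol F3. This lithiation–borylation–oxidation forms C3a–C3; retentive borylation followed by invertive migration means (+)-sparteine again leads to 1S.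
 - Alkoxide- and methoxy-directed ortho-lithiation of F3 (n-BuLi, TMEDA, Et2O, 0 °C) at the position between the two groups (C7a), carboxylation with CO2 and mild acidification would close the lactone. This forms C7a–C1 and gives (3S)-3-(9-{2-[(3S)-3-(tert-butyldimethylsilyloxy)butyl]-1,3-dioxolan-2-yl}nonyl)-7-methoxy-5-(triisopropylsilyloxy)isobenzofuran-1(3H)-one F4.
 - 1 M HCl in THF at room temperature would remove the dioxolane and the TBS ether and return to the route at 19.

2. Step 10. Expulsion of diisopropylamine from the doubly ortho-substituted amide may be slow, and prolonged heating in acid may dehydrate the freed 4-hydroxy ketone to a cyclic enol ether or strip the aryl silyl ether unevenly. The fallback reduces the amide carbon instead of substituting at it; it sets out from 18 and returns at 19.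
 - Cp2Zr(H)Cl in THF at room temperature should reduce the tertiary amide to the aldehyde stage, which the neighbouring hydroxyl captures as (3S)-3-(9-{2-[(3S)-3-(tert-butyldimethylsilyloxy)butyl]-1,3-dioxolan-2-yl}nonyl)-7-methoxy-5-(triisopropylsilyloxy)-1,3-dihydroisobenzofuran-1-ol F5 (mixture at C1).
 - Oxidation of the lactol with Ag2CO3 on Celite in toluene at 80 °C would give the protected phthalide (3S)-3-(9-{2-[(3S)-3-(tert-butyldimethylsilyloxy)butyl]-1,3-dioxolan-2-yl}nonyl)-7-methoxy-5-(triisopropylsilyloxy)isobenzofuran-1(3H)-one F6 (the same compound as F4).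
 - 1 M HCl in THF at room temperature would then unmask ketone and alcohol without heating and return at 19.

3. Step 4. Wurtz coupling during magnesium insertion, or attack of the Grignard reagent on the carbamate carbonyl of a second molecule, may erode the coupling. The fallback carries the terminal oxygen as a benzyl ether and installs the carbamate last; it sets out from 1 and 6 and returns at 9.
 - Alcohol 1 would be benzylated under acidic conditions (benzyl 2,2,2-trichloroacetimidate, TfOH cat., CH2Cl2) to benzyl 10-bromodecyl ether F7.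
 - Its Grignard reagent (Mg, THF) would be added to 6 to give (2S)-15-(benzyloxy)-2-(tert-butyldimethylsilyloxy)pentadecan-5-one F8.
 - Noyori ketalization as in step 5 would give 2-[10-(benzyloxy)decyl]-2-[(3S)-3-(tert-butyldimethylsilyloxy)butyl]-1,3-dioxolane F9.
 - Hydrogenolysis (H2, Pd/C, EtOAc with a trace of Et3N) would free 10-{2-[(3S)-3-(tert-butyldimethylsilyloxy)butyl]-1,3-dioxolan-2-yl}decan-1-ol F10.
 - Carbamoylation with 2 (NaH, THF, reflux) would return to the route at 9.

**Further compounds**
F1 | step 9 | (3-bromo-5-methoxyphenoxy)triisopropylsilane | COc1cc(Br)cc(O[Si](C(C)C)(C(C)C)C(C)C)c1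
F2 | step 9 | 2-[3-methoxy-5-(triisopropylsilyloxy)phenyl]-4,4,5,5-tetramethyl-1,3,2-dioxaborolane | COc1cc(B2OC(C)(C)C(C)(C)O2)cc(O[Si](C(C)C)(C(C)C)C(C)C)c1
F3 | step 9 | (1S)-1-[3-methoxy-5-(triisopropylsilyloxy)phenyl]-10-{2-[(3S)-3-(tert-butyldimethylsilyloxy)butyl]-1,3-dioxolan-2-yl}decan-1-ol | COc1cc(O[Si](C(C)C)(C(C)C)C(C)C)cc([C@@H](O)CCCCCCCCCC2(CC[C@H](C)O[Si](C)(C)C(C)(C)C)OCCO2)c1
F4 | step 9 | (3S)-3-(9-{2-[(3S)-3-(tert-butyldimethylsilyloxy)butyl]-1,3-dioxolan-2-yl}nonyl)-7-methoxy-5-(triisopropylsilyloxy)isobenzofuran-1(3H)-one | COc1cc(O[Si](C(C)C)(C(C)C)C(C)C)cc2c1C(=O)O[C@H]2CCCCCCCCCC3(CC[C@H](C)O[Si](C)(C)C(C)(C)C)OCCO3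
F5 | step 10 | (3S)-3-(9-{2-[(3S)-3-(tert-butyldimethylsilyloxy)butyl]-1,3-dioxolan-2-yl}nonyl)-7-methoxy-5-(triisopropylsilyloxy)-1,3-dihydroisobenzofuran-1-ol, mixture at C1 | COc1cc(O[Si](C(C)C)(C(C)C)C(C)C)cc2c1C(O)O[C@H]2CCCCCCCCCC3(CC[C@H](C)O[Si](C)(C)C(C)(C)C)OCCO3
F6 | step 10 | (3S)-3-(9-{2-[(3S)-3-(tert-butyldimethylsilyloxy)butyl]-1,3-dioxolan-2-yl}nonyl)-7-methoxy-5-(triisopropylsilyloxy)isobenzofuran-1(3H)-one | COc1cc(O[Si](C(C)C)(C(C)C)C(C)C)cc2c1C(=O)O[C@H]2CCCCCCCCCC3(CC[C@H](C)O[Si](C)(C)C(C)(C)C)OCCO3
F7 | step 4 | benzyl 10-bromodecyl ether | BrCCCCCCCCCCOCc1ccccc1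
F8 | step 4 | (2S)-15-(benzyloxy)-2-(tert-butyldimethylsilyloxy)pentadecan-5-one | C[C@H](O[Si](C)(C)C(C)(C)C)CCC(=O)CCCCCCCCCCOCc1ccccc1
F9 | step 4 | 2-[10-(benzyloxy)decyl]-2-[(3S)-3-(tert-butyldimethylsilyloxy)butyl]-1,3-dioxolane | C[C@H](O[Si](C)(C)C(C)(C)C)CCC1(CCCCCCCCCCOCc2ccccc2)OCCO1
F10 | step 4 | 10-{2-[(3S)-3-(tert-butyldimethylsilyloxy)butyl]-1,3-dioxolan-2-yl}decan-1-ol | C[C@H](O[Si](C)(C)C(C)(C)C)CCC1(CCCCCCCCCCO)OCCO1
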